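Q in this flask has to be placed in time: racemic D and E with G and the single-handed catalyst X, closed and isothermal.

all flasks: X 5.2 mM

| run | D | E | G | remark | time |
|---|---|---|---|---|---|
| blue | 29 mM | 29 mM | 120 mM | run made earlier |  |
| green | 29 mM | 29 mM | 190 mM | run made earlier |  |
| red | 44 mM | 44 mM | 87 mM | run made earlier |  |
| flask | 29 mM | 29 mM | 87.0 mM |  | 30 min |

- blue (time / min: Q / %, D / %): 0.417: 8.0, 40.8; 1.33: 11.0, 34.8; 4.00: 8.8, 32.4; 12.0: 8.5, 32.8; 40.0: 9.6, 32.5
- green (time / min: Q / %, D / %): 0.417: 10.5, 38.5; 1.33: 11.3, 33.0; 4.00: 9.2, 33.0; 12.0: 8.5, 33.0; 40.0: 8.9, 32.4
- red (time / min: Q / %, D / %): 0.417: 6.1, 42.4; 1.33: 9.5, 36.1; 4.00: 9.6, 33.2; 12.0: 8.5, 32.7; 40.0: 8.8, 32.4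

(standard deviation of a reading: 0.3 percentage points)

- X is single-handed; D and E are mirror images of each other, charged as a racemate, each of them at the stated concentration

- the moment within 30 min at which there is most Q
- the amount of Q, in percent of the D and E together charged, at that time
- earliest time at which at least nineteen twentieths of that best amount are there, in min
- latest time at which they still are, in min

I built the flask up one process at a time. The main step by itself, G + X + D to Q at steady [G] and [X], is a pseudo-first-order decay of D towards zero. The readings refused that: at 40.0 min D stood at 32.5%, 32.4% and 32.4% in blue, green and red, averaging 32.4% out of the 50.0% charged.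

So I added a second process, which I assumed: X lost to G, first order in each. Dividing the rate of D by the rate of X cancels [G] and time, and the integral reads ln(charged [D]/[D]) = n(charged [X] − [X]). I call n the catalyst's reach, 0.0832 /mM: the logarithm of charged D over D remaining, per mM of X lost, read here with the 5.2 mM of X taken as lost at the plateau. Neither [G] nor charged [D] stands on the right side, and those plateaus came from [G] of 87 mM to 190 mM and [D] of 29 mM to 44 mM, differing by no more than the scatter of 0.3 percentage points. In percent, then, the flask should read like red, which has the same [G] and [X]. The flask should lose 17.6% of the D and E together charged as D.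

Last came the rest: red's Q stood near 8.8%, about half of that, after blue had read 11.0% at 1.33 min. I therefore let Q pass reversibly into a further product. Red read 9.5% at 1.33 min and 9.6% at 4.00 min, so I placed the flask's top between those times, at or above those readings.

The forecast gave 10% at 1.8 min, with the window from 1.1 min to 3 min. It differed from me on the plateau: “the plateau needs no catalyst death”.

The flask gave 9.92% at 1.68 min, with the window from 1.03 min to 3.15 min.

    G + X + D → X + Q (k = 17.9 /M²/s)
    G + X + E → X + J (k = 0.263 /M²/s)
    G + X → L (k = 0.217 /M/s)
    Q ⇌ J (k = 0.00918 /s)

At 1.68 min this flask held 18.0% of its catalyst as X and 82.0% as L, and the reach then gives D at 35.1% of the charge, against 35.2% in the flask. A neighbour flask, like this one but charged with 8.8 mM of X, reached 0% X and 100% L at 30.0 min. The reach gives 48.1% of its charged D remaining, and that neighbour flask kept 48%. Half of the D consumed gives Q at 13.0%, and that neighbour flask held 13.2% at that time, after a top of 14.6%.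

The runs come from a simulation on assumed constants, and the scatter is random.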